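**Numbering.** Xenicane numbering is used throughout: C1 acetal carbon, O2, C3=C4 enol ether, C4a and C11a ring fusion, C5–C11 the rest of ring A, C7 methyl, C7–C8 epoxide, C11=C19 methylene, C12 the acetoxy carbinol, C13–C15 the enoate arm. From the SMILES the target is (1R,4aS,7S,8R,11aR,12S) with an E enoate.

## The problem

The target is a xenicane: a nine-membered carbocycle (ring A: C4a, C5–C11, C11a) trans-fused through C4a and C11a to a 2-acetoxy-3,4-dihydro-2H-pyran (ring B: C1, O2, C3=C4, C4a, C11a). Ring A carries a cis-7,8-epoxide with the C7 methyl group and the exocyclic C11=C19 methylene; C4 carries an arm that starts at the acetoxy carbinol C12 and ends in an (E)-2-methyl enoate. Six stereocentres must be set. C7/C8 are a remote pair that an allylic-alcohol epoxidation can fix early and absolutely. C12 is isolated on the side chain and needs its own reagent control. C4a/C11a are contiguous and best made together, and C1, an acylated lactol, then follows from C11a. Almost every functional group is fragile: the acyl acetal at C1, the enol ether C3=C4 with its allylic acetate at C12 (a vinylogous acylal), the trisubstituted epoxide, and a methylene that slips into conjugation in any open-chain C1 carbonyl precursor. Closing the nine-membered ring is the central risk. The enabling feature is that C1 and C3 are the ends of a masked 1,5-dialdehyde whose central bond C11a–C4a is also the bond that closes ring A. If that bond is made from a C1 enamine and a C3 enal, the C3 enol oxygen can add to C1, so ring A, ring B and three stereocentres arise in one event.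

## Retrosynthesis

**C1–O acyl bond (25 ⇒ 24).** The anomeric acetate is the most labile group, so it is put on last by acylating lactol 24. Any earlier introduction would expose an acyl acetal to every later reagent. The forward step only has to trap the right anomer.

**C11a–C4a and O2–C1 (24 ⇒ 22).** Cutting both bonds opens ring A and ring B at once and leads to the acyclic epoxy dialdehyde 22 (C1 aldehyde, C3 enal). Neighbouring cuts inside ring A (C7=C8, C10–C11) would close only the carbocycle and leave ring B, the trans fusion and the C1/C3 oxidation pattern to be built separately. The precursor keeps only three stereocentres (C7, C8, C12), all remote from each other and accessible by acyclic methods. The forward reaction must achieve a nine-membered closure, α- rather than γ-attack of a dienamine, catalyst control of C11a/C4a, and survival of the C12 acetate next to a transient C3 enol.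

**C1 and C3 carbonyls (22 ⇒ 21 ⇒ 20).** The β,γ-unsaturated C1 aldehyde cannot be carried, so both aldehydes come from primary alcohols in the last step before cyclisation (diol 21). These are masked as the bis-silyl ether 20 while the side chain is finished.

**C14=C15 and C12–C13 (20 ⇒ 18 + 19; 18 ⇒ 17 ⇒ 15).** The enoate is cut at its double bond to terminal alkene 18 and methyl methacrylate 19 (cross-metathesis). The homoallylic acetate 18 comes from alcohol 17 by reagent-controlled allylboration of the C12 aldehyde 15. This sets C12 where no neighbouring stereocentre can help. A one-step vinylogous Mukaiyama aldol with a tiglate dienolate would be shorter, but its Lewis acids are also reagents for opening the trisubstituted epoxide, so the two-step boron/ruthenium sequence is preferred.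

**C4–C12 (15 ⇒ 13 ⇒ 12).** C12 must sit cis to C5 on the C4=C4a double bond, the less stable position for a carbonyl carbon. Condensation chemistry would put it trans, so it is introduced as a formyl group on a geometrically fixed vinyl metal (vinyllithium 14 from iodide 13, the bis-silyl ether of 12).

**C4–I and C4a–H across an alkyne (12 ⇒ 10 ⇒ 8).** The (Z)-2-iodo-allylic alcohol 12 is the product of anti addition of H and a metal across the C4≡C4a alkyne of 10, with the metal next to the C3 hydroxyl. Hydroxyl-directed trans-hydrostannation does exactly this. C3 itself is formaldehyde added to the terminal alkyne of 8.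

**C9–C10 (8 ⇒ 5 + 6).** The methylene-bearing C1/C11a/C11/C19/C10 unit is 3-methylbut-3-en-1-ol 6, used as its allylic dianion 7. The electrophile is the epoxy tosylate 5. This cut joins a commercial five-carbon piece to the chain in one step. It requires displacement at C9 without touching the adjacent epoxide.

**Epoxide (5 ⇒ 4 ⇒ 3).** C7 and C8 come from Sharpless epoxidation of the Z-allylic alcohol 3, the only point in the route where the C9 hydroxyl is available to direct it.

**Alkyne and chain end (3 ⇒ 2 ⇒ 1).** The alkyne is a one-carbon homologation of aldehyde 2, which is the ozonolysis product of neryl acetate 1. The isopropylidene end is cleaved first, before the C11=C19 methylene exists, so no alkene has to be distinguished from a 1,1-disubstituted one later.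

## Roads not taken

**Alternative 1:** The cut removes the C4a–C4 and C11a–C1 bonds from a preformed ring A, leading back to (2Z,6Z)-6-methylcyclonona-2,6-dienone A1.
- *Forward key step:* a chiral silylium-type Lewis acid adds a silyl ketene acetal to C4a of A1, and the resulting enol silane is trapped at C11a by an orthoformate-derived carbenium ion, giving the trans-disubstituted cyclononenone A2.
- *Merits:* ring A exists before any stereocentre is set. Conjugate addition followed by anti trapping is a dependable way to a trans C4a/C11a pair, and the reaction types are known.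
- *Weak points:* A1 is itself a nine-membered ring that must be made, so the medium-ring problem is moved, not solved. A2 still needs ring B closed from two acetals, the C11 ketone methylenated next to the epimerisable C11a, the C12 ester turned into a carbinol with a new stereocentre and the enoate arm, and C7=C8 epoxidised in the presence of an electron-rich enol ether.
- *Comparison:* this road is safer than the chosen plan for the ring fusion. The chosen plan sets against it a precursor made entirely by acyclic chemistry, with epoxide and side chain already in place, and one step after the key step instead of many.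

**Alternative 2:** The cut is a radical ring enlargement: ring A of A4 is traced back to the cyclopropane-fused eight-membered xanthate A3.
- *Forward key step:* tin hydride and a radical initiator generate the C19 cyclopropylcarbinyl radical from A3. Its opening cleaves C9–C11, creates the C11=C19 methylene and, after hydrogen transfer to C9, gives the Z-cyclononene A4 fused to the 1-methoxy-dihydropyran-4-carboxylate.
- *Merits:* the medium ring forms by irreversible, strain-driven β-scission rather than by an entropically poor closure, and the methylene appears in the same step. While the C4 ester is present, the enol ether is deactivated and C7=C8 could be epoxidised chemoselectively.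
- *Weak points:* A3 needs a quaternary C11 in a bicyclo[6.1.0] framework and many steps. The ring-opened C9 radical is allylic to C7=C8, so hydrogen can be delivered at C7 and scramble alkene position and geometry. The C12 carbinol, its stereocentre and the arm must then be grown from an ester beside an acid-labile acetal, and OMe at C1 exchanged for OAc.
- *Comparison:* ring formation here is more secure than in the chosen plan. The chosen plan answers with brevity, catalyst control of the fusion and no late oxidation-state changes.

**Alternative 3:** The cut is a Grob fragmentation: the nine-membered ring of A6 is traced back to the tricyclic hydroxy tosylate A5 (a six-five bicycle with the C7–C11 bond).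
- *Forward key step:* an alkoxide base generates the C11 tertiary alkoxide of A5; C7–C11 and C8–O break, and C11=O and the Z-C7=C8 double bond form to give the cyclononenone A6.
- *Merits:* this is the most reliable way to a nine-membered carbocycle, stereospecific for the Z alkene, and it uses robust six- and five-ring chemistry for stereocontrol.
- *Weak points:* A5 needs two ring-fusion quaternary centres and an antiperiplanar tosylate. A6 then needs methylenation of a hindered ketone next to C11a (risk of epimerising the trans fusion), construction of C12 and the arm from the ester, a substrate-controlled epoxidation, and the C1 acetal exchange.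
- *Comparison:* if only certainty of ring formation counted, this road would win. The chosen plan trades that certainty for a much shorter sequence in which every stereocentre except the fusion pair is set by a standard acyclic method.

Key step: step 15

Assumption: (−)-Ipc2B(allyl), the reagent derived from (+)-α-pinene, is taken to attack the Si face of the hindered (Z)-enal 15 as it does with benzaldehyde and simple enals; if the sense were reversed for this substrate, the enantiomeric reagent would be used.

## Route

Step 1
Reactants: 1 neryl acetate [(2Z)-3,7-dimethylocta-2,6-dien-1-yl acetate]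
Product: 2 (2Z)-3-methyl-6-oxohex-2-en-1-yl acetate
Conditions: O3 (about 1 equiv), CH2Cl2, −78 °C; then Me2S, −78 °C to rt
Reagents that add atoms: ozone, O=[O+][O-]
Why: Ozonolysis; the 6,7-alkene is the more electron-rich one because the allylic acetate deactivates the 2,3-alkene, so one equivalent of ozone should cleave only the isopropylidene end and leave the Z-trisubstituted alkene (later C7=C8) intact.

Step 2
Reactants: 2 (2Z)-3-methyl-6-oxohex-2-en-1-yl acetate
Product: 3 (2Z)-3-methylhept-2-en-6-yn-1-ol
Conditions: dimethyl (1-diazo-2-oxopropyl)phosphonate, K2CO3, MeOH, 0 °C to rt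
Reagents that add atoms: dimethyl (1-diazo-2-oxopropyl)phosphonate, CC(=O)C(=[N+]=[N-])P(=O)(OC)OC
Why: Ohira–Bestmann homologation turns the aldehyde into the terminal alkyne (C4a≡C4); the same K2CO3/MeOH methanolyses the allylic acetate and frees the C9 hydroxyl needed for the next step.

Step 3
Reactants: 3 (2Z)-3-methylhept-2-en-6-yn-1-ol
Product: 4 [(2R,3S)-3-(but-3-yn-1-yl)-3-methyloxiran-2-yl]methanol
Conditions: Ti(OiPr)4 (10 mol %), D-(−)-diethyl tartrate (12 mol %), t-BuOOH, 4 Å MS, CH2Cl2, −20 °C
Reagents that add atoms: tert-butyl hydroperoxide, CC(C)(C)OO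
Why: Sharpless asymmetric epoxidation of the Z-allylic alcohol; the D-(−)-tartrate delivers oxygen to the face that gives the (2R,3S)-oxirane (the sense known for nerol), which sets C8 as R and C7 as S; the alkyne is inert.

Step 4
Reactants: 4 [(2R,3S)-3-(but-3-yn-1-yl)-3-methyloxiran-2-yl]methanol
Product: 5 [(2R,3S)-3-(but-3-yn-1-yl)-3-methyloxiran-2-yl]methyl 4-methylbenzenesulfonate
Conditions: TsCl, Et3N, DMAP (cat.), CH2Cl2, 0 °C
Reagents that add atoms: 4-methylbenzenesulfonyl chloride, Cc1ccc(cc1)S(Cl)(=O)=O
Why: Sulfonylation of the primary alcohol gives an isolable C9 electrophile without touching the epoxide.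

Step 5
Reactants: 5 epoxy tosylate; 6 3-methylbut-3-en-1-ol
Product: 8 5-[(2R,3S)-3-(but-3-yn-1-yl)-3-methyloxiran-2-yl]-3-methylidenepentan-1-ol, via dilithiated 3-methylbut-3-en-1-ol 7 (not isolated)
Conditions: 6, n-BuLi (2 equiv), TMEDA, Et2O, 0 °C to rt; then 7 (3 equiv), CuI (10 mol %), THF, −78 °C, add 5, −78 to −30 °C; NH4Cl
Reagents that add atoms: none
Why: SN2 alkylation of the allylic C,O-dianion at the primary sulfonate forms C9–C10; copper-assisted displacement of 2,3-epoxy sulfonates by carbon nucleophiles at the sulfonate carbon is established and the trisubstituted epoxide is the slower electrophile. One equivalent of 7 is consumed by the acetylenic C–H, which returns on work-up, and the 2-substituted allyl anion is symmetric, so only one regioisomer can form.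

Step 6
Reactants: 8 epoxy enyne alcohol
Product: 10 5-[(2R,3S)-3-(5-hydroxypent-3-yn-1-yl)-3-methyloxiran-2-yl]-3-methylidenepentan-1-ol, via lithium alkoxide acetylide 9 (not isolated)
Conditions: n-BuLi (2.2 equiv), THF, −78 to 0 °C; (CH2O)n, 0 °C to rt
Reagents that add atoms: paraformaldehyde (formaldehyde), C=O
Why: Deprotonation of the hydroxyl and the terminal alkyne, then addition of the acetylide to formaldehyde; a standard hydroxymethylation that brings in C3 as a propargylic alcohol.

Step 7
Reactants: 10 propargylic diol
Product: 12 5-[(2R,3S)-3-[(3Z)-5-hydroxy-4-iodopent-3-en-1-yl]-3-methyloxiran-2-yl]-3-methylidenepentan-1-ol, via Z-vinylstannane 11 (not isolated)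
Conditions: Bu3SnH (1.2 equiv), [Cp*RuCl]4 (2.5 mol %), CH2Cl2, rt; then I2 (1.2 equiv), 0 °C
Reagents that add atoms: iodine, II
Why: Hydroxyl-directed ruthenium-catalysed trans-hydrostannation: the propargylic OH steers tin to the proximal alkyne carbon C4 and hydrogen adds anti at C4a. Iododestannylation with retention then gives the (Z)-iodide with iodine cis to C5, the position C12 must occupy.

Step 8
Reactants: 12 (Z)-iodo diol
Product: 13 bis(tert-butyldimethylsilyl) ether of 12 (C1–O and C3–O silylated)
Conditions: TBSCl (2.5 equiv), imidazole, DMF, rt
Reagents that add atoms: tert-butyldimethylsilyl chloride, CC(C)(C)[Si](C)(C)Cl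
Why: Silylation of both primary alcohols with one reagent, so that both can later be released together.

Step 9
Reactants: 13 bis-silylated (Z)-vinyl iodide
Product: 15 (2Z)-2-[(tert-butyldimethylsilyloxy)methyl]-5-{(2S,3R)-3-[5-(tert-butyldimethylsilyloxy)-3-methylidenepentyl]-2-methyloxiran-2-yl}pent-2-enal, via Z-vinyllithium 14 (not isolated)
Conditions: t-BuLi (2.1 equiv), Et2O, −78 °C; DMF, −78 °C; pH 7 buffer
Reagents that add atoms: N,N-dimethylformamide, CN(C)C=O
Why: Iodine–lithium exchange with retention of alkene geometry, then formylation with DMF, places the C12 carbonyl cis to C5. At −78 °C the 2-lithioallyl silyl ether should be formylated faster than it eliminates silanolate or attacks the fully substituted epoxide carbon.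

Step 10
Reactants: 15 (Z)-enal
Product: 17 (4S,5Z)-5-[(tert-butyldimethylsilyloxy)methyl]-8-{(2S,3R)-3-[5-(tert-butyldimethylsilyloxy)-3-methylidenepentyl]-2-methyloxiran-2-yl}octa-1,5-dien-4-ol, via diisopinocampheylborinate 16 (not isolated)
Conditions: (−)-Ipc2B(allyl) (1.5 equiv, salt-free), Et2O, −78 °C; then NaOH, H2O2, 0 °C to rt
Reagents that add atoms: (−)-B-allyldiisopinocampheylborane, C=CCB([C@@H]1C[C@@H]2C[C@H]([C@H]1C)C2(C)C)[C@@H]1C[C@@H]2C[C@H]([C@H]1C)C2(C)C
Why: Brown allylboration through a chair-like six-membered transition state; the pinene-derived reagent alone controls the face (Si face of C12) and sets C12 as S, with no nearby stereocentre to oppose it. The boron reagent at −78 °C should leave the epoxide and the Z geometry of the enal untouched.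

Step 11
Reactants: 17 homoallylic alcohol
Product: 18 (4S,5Z)-octa-1,5-dien-4-yl acetate corresponding to 17 (C12–OAc)
Conditions: Ac2O, pyridine, DMAP (cat.), CH2Cl2, 0 °C to rt
Reagents that add atoms: acetic anhydride, CC(=O)OC(C)=O
Why: Acylation of the secondary allylic alcohol installs the C12 acetate of the target while C1 and C3 are still silylated.

Step 12
Reactants: 18 homoallylic acetate; 19 methyl methacrylate
Product: 20 methyl (2E,5S,6Z)-5-acetoxy-6-[(tert-butyldimethylsilyloxy)methyl]-9-{(2S,3R)-3-[5-(tert-butyldimethylsilyloxy)-3-methylidenepentyl]-2-methyloxiran-2-yl}-2-methylnona-2,6-dienoate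
Conditions: 19 (20 equiv), second-generation Hoveyda–Grubbs catalyst RuCl2(H2IMes)(=CH-C6H4-2-OiPr) (5–10 mol %), CH2Cl2, 40 °C
Reagents that add atoms: none
Why: Olefin cross-metathesis between the terminal alkene and the methacrylate; the 2-methyl enoate forms as the E isomer under thermodynamic control. The 1,1-disubstituted C11=C19 and trisubstituted C4=C4a alkenes are too hindered to enter the catalytic cycle at a useful rate.

Step 13
Reactants: 20 bis-silyl ether
Product: 21 methyl (2E,5S,6Z)-5-acetoxy-6-(hydroxymethyl)-9-[(2S,3R)-3-(5-hydroxy-3-methylidenepentyl)-2-methyloxiran-2-yl]-2-methylnona-2,6-dienoate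
Conditions: HF·pyridine, pyridine, THF, 0 °C
Reagents that add atoms: none
Why: Fluoride cleavage of the two primary silyl ethers; pyridine-buffered HF at 0 °C should spare the epoxide, the enoate and the secondary acetate, and the short cold exposure limits acetyl migration to O3.

Step 14
Reactants: 21 diol
Product: 22 methyl (2E,5S,6E)-5-acetoxy-6-formyl-2-methyl-9-[(2S,3R)-2-methyl-3-(3-methylidene-5-oxopentyl)oxiran-2-yl]nona-2,6-dienoate (C1 aldehyde, C3 enal)
Conditions: Dess–Martin periodinane (3 equiv), NaHCO3, CH2Cl2, 0 °C; used at once
Reagents that add atoms: none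
Why: Dess–Martin oxidation of both primary alcohols under bicarbonate buffer; neutral, non-enolising conditions are chosen so that the C1 aldehyde stays β,γ-unsaturated, and the crude dialdehyde goes straight into the cyclisation.

Step 15
Reactants: 22 epoxy dialdehyde
Product: 24 C1 lactol of the target (1-O-deacetyl compound; 1S,4aS,7S,8R,11aR,12S), via C1 pyrrolidinyl N,O-acetal 23 (not isolated)
Conditions: (R)-α,α-diphenylprolinol trimethylsilyl ether (20 mol %), PhCO2H (20 mol %), toluene, 0.002 M (slow addition of 22), 0 °C to rt; aqueous work-up
Reagents that add atoms: none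
Why: Proposed new method: the secondary amine condenses with the unhindered, enolisable C1 aldehyde (the α-branched enal forms iminium ions only sluggishly) to give the E-dienamine N–C1=C11a–C11=C19, whose α-carbon C11a adds to the enal β-carbon C4a; the C3 enol oxygen then closes onto the C1 iminium carbon to give aminal 23, and water releases lactol 24 and the catalyst, so overall the step is an intramolecular inverse-electron-demand oxa-Diels–Alder reaction of an enamine with an enal. The closest known chemistry is the amine-catalysed intramolecular Michael addition of an aldehyde to an enal with lactol formation for five- and six-membered carbocycles, together with intermolecular enamine/enone hetero-Diels–Alder reactions and α-alkylations of dienamines. Ring A closes in a 9-exo-trig mode (C4=C4a lies outside the new ring) and ring B in a 6-exo-trig mode (oxygen onto C1=N+). C11a is set by the catalyst: the diphenyl(silyloxy)methyl arm of the (R)-amine shields the Si face of the E-dienamine, so C4a bonds to the Re face and gives 11aR. C4a follows from the synclinal, nitrogen-endo arrangement of E-dienamine and E-enal that is normal for enamine Michael additions and gives the trans (4aS) fusion, with the epoxide and C12 acting only as secondary bias. C1 forms as an equilibrating lactol and is fixed in step 16. The step needs α- over γ-attack of the dienamine and intra- over intermolecular addition: only the α-adduct can be captured as the six-membered aminal, which drains the reversible Michael manifold toward 23, while high dilution and the turn imposed by the cis-epoxide favour closure. The fast O–C1 bond formation is also what should keep the C3 enolate from expelling the C12 acetate.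

Step 16
Reactants: 24 lactol
Product: 25 target, methyl (2E,5S)-5-acetoxy-5-[(1R,4aS,7S,8R,11aR)-1-acetoxy-7,8-epoxy-7-methyl-11-methylidene-1,4a,5,6,7,8,9,10,11,11a-decahydrocyclonona[c]pyran-4-yl]-2-methylpent-2-enoate (xenicane numbering)
Conditions: Ac2O, pyridine, DMAP (cat.), CH2Cl2, 0 °C
Reagents that add atoms: acetic anhydride, CC(=O)OC(C)=O
Why: O-Acylation of the lactol; the hydroxyl trans to the C11a–C11 bond (pseudo-equatorial) is expected to be the more stable and more nucleophilic anomer, and the anomers should interconvert by ring-chain tautomerism, so the (1R)-acetate should predominate.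

## Compound list

1 | neryl acetate, (2Z)-3,7-dimethylocta-2,6-dien-1-yl acetate | CC(C)=CCC/C(C)=C\COC(C)=O | starting material
2 | (2Z)-3-methyl-6-oxohex-2-en-1-yl acetate | O=CCC/C(C)=C\COC(C)=O | intermediate
3 | (2Z)-3-methylhept-2-en-6-yn-1-ol | C#CCC/C(C)=C\CO | intermediate
4 | [(2R,3S)-3-(but-3-yn-1-yl)-3-methyloxiran-2-yl]methanol | OC[C@H]1O[C@@]1(C)CCC#C | intermediate
5 | [(2R,3S)-3-(but-3-yn-1-yl)-3-methyloxiran-2-yl]methyl 4-methylbenzenesulfonate | Cc1ccc(cc1)S(=O)(=O)OC[C@H]1O[C@@]1(C)CCC#C | intermediate
6 | 3-methylbut-3-en-1-ol | C=C(C)CCO | starting material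
7 | lithium 3-(lithiomethyl)but-3-en-1-olate (C,O-dianion of 6; not isolated) | [Li]CC(=C)CCO[Li] | intermediate
8 | 5-[(2R,3S)-3-(but-3-yn-1-yl)-3-methyloxiran-2-yl]-3-methylidenepentan-1-ol | C=C(CCO)CC[C@H]1O[C@@]1(C)CCC#C | intermediate
9 | lithium alkoxide and lithium acetylide of 8 (O,C-dilithio; not isolated) | C=C(CCO[Li])CC[C@H]1O[C@@]1(C)CCC#C[Li] | intermediate
10 | 5-[(2R,3S)-3-(5-hydroxypent-3-yn-1-yl)-3-methyloxiran-2-yl]-3-methylidenepentan-1-ol | C=C(CCO)CC[C@H]1O[C@@]1(C)CCC#CCO | intermediate
11 | 5-[(2R,3S)-3-[(3Z)-5-hydroxy-4-(tributylstannyl)pent-3-en-1-yl]-3-methyloxiran-2-yl]-3-methylidenepentan-1-ol (not isolated) | C=C(CCO)CC[C@H]1O[C@@]1(C)CC/C=C(\[Sn](CCCC)(CCCC)CCCC)CO | intermediate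
12 | 5-[(2R,3S)-3-[(3Z)-5-hydroxy-4-iodopent-3-en-1-yl]-3-methyloxiran-2-yl]-3-methylidenepentan-1-ol | C=C(CCO)CC[C@H]1O[C@@]1(C)CC/C=C(\I)CO | intermediate
13 | bis(tert-butyldimethylsilyl) ether of 12 (C1–OTBS, C3–OTBS, Z-vinyl iodide at C4) | C=C(CCO[Si](C)(C)C(C)(C)C)CC[C@H]1O[C@@]1(C)CC/C=C(\I)CO[Si](C)(C)C(C)(C)C | intermediate
14 | Z-vinyllithium from 13 (lithium at C4 in place of iodine; not isolated) | C=C(CCO[Si](C)(C)C(C)(C)C)CC[C@H]1O[C@@]1(C)CC/C=C(\[Li])CO[Si](C)(C)C(C)(C)C | intermediate
15 | (2Z)-2-[(tert-butyldimethylsilyloxy)methyl]-5-{(2S,3R)-3-[5-(tert-butyldimethylsilyloxy)-3-methylidenepentyl]-2-methyloxiran-2-yl}pent-2-enal | C=C(CCO[Si](C)(C)C(C)(C)C)CC[C@H]1O[C@@]1(C)CC/C=C(\C=O)CO[Si](C)(C)C(C)(C)C | intermediate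
16 | diisopinocampheylborinate of 17 (O12–B(Ipc)2; not isolated) | C=C(CCO[Si](C)(C)C(C)(C)C)CC[C@H]1O[C@@]1(C)CC/C=C(/CO[Si](C)(C)C(C)(C)C)[C@H](CC=C)OB([C@@H]1C[C@@H]2C[C@H]([C@H]1C)C2(C)C)[C@@H]1C[C@@H]2C[C@H]([C@H]1C)C2(C)C | intermediate
17 | (4S,5Z)-5-[(tert-butyldimethylsilyloxy)methyl]-8-{(2S,3R)-3-[5-(tert-butyldimethylsilyloxy)-3-methylidenepentyl]-2-methyloxiran-2-yl}octa-1,5-dien-4-ol | C=C(CCO[Si](C)(C)C(C)(C)C)CC[C@H]1O[C@@]1(C)CC/C=C(/CO[Si](C)(C)C(C)(C)C)[C@H](CC=C)O | intermediate
18 | (4S,5Z)-5-[(tert-butyldimethylsilyloxy)methyl]-8-{(2S,3R)-3-[5-(tert-butyldimethylsilyloxy)-3-methylidenepentyl]-2-methyloxiran-2-yl}octa-1,5-dien-4-yl acetate | C=C(CCO[Si](C)(C)C(C)(C)C)CC[C@H]1O[C@@]1(C)CC/C=C(/CO[Si](C)(C)C(C)(C)C)[C@H](CC=C)OC(C)=O | intermediate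
19 | methyl methacrylate | C=C(C)C(=O)OC | starting material
20 | methyl (2E,5S,6Z)-5-acetoxy-6-[(tert-butyldimethylsilyloxy)methyl]-9-{(2S,3R)-3-[5-(tert-butyldimethylsilyloxy)-3-methylidenepentyl]-2-methyloxiran-2-yl}-2-methylnona-2,6-dienoate | C=C(CCO[Si](C)(C)C(C)(C)C)CC[C@H]1O[C@@]1(C)CC/C=C(/CO[Si](C)(C)C(C)(C)C)[C@H](C/C=C(\C)C(=O)OC)OC(C)=O | intermediate
21 | methyl (2E,5S,6Z)-5-acetoxy-6-(hydroxymethyl)-9-[(2S,3R)-3-(5-hydroxy-3-methylidenepentyl)-2-methyloxiran-2-yl]-2-methylnona-2,6-dienoate | C=C(CCO)CC[C@H]1O[C@@]1(C)CC/C=C(/CO)[C@H](C/C=C(\C)C(=O)OC)OC(C)=O | intermediate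
22 | methyl (2E,5S,6E)-5-acetoxy-6-formyl-2-methyl-9-[(2S,3R)-2-methyl-3-(3-methylidene-5-oxopentyl)oxiran-2-yl]nona-2,6-dienoate | C=C(CC=O)CC[C@H]1O[C@@]1(C)CC/C=C(/C=O)[C@H](C/C=C(\C)C(=O)OC)OC(C)=O | intermediate
23 | C1 N,O-acetal of 24 carrying (R)-2-[diphenyl(trimethylsilyloxy)methyl]pyrrolidin-1-yl at C1 in place of OH (C1 configuration open; not isolated) | C=C1CC[C@H]2O[C@@]2(C)CC[C@@H]2C([C@H](C/C=C(\C)C(=O)OC)OC(C)=O)=COC(N3CCC[C@@H]3C(c3ccccc3)(c3ccccc3)O[Si](C)(C)C)[C@@H]12 | intermediate
24 | C1 lactol, methyl (2E,5S)-5-acetoxy-5-[(1S,4aS,7S,8R,11aR)-7,8-epoxy-1-hydroxy-7-methyl-11-methylidene-1,4a,5,6,7,8,9,10,11,11a-decahydrocyclonona[c]pyran-4-yl]-2-methylpent-2-enoate | C=C1CC[C@H]2O[C@@]2(C)CC[C@@H]2C([C@H](C/C=C(\C)C(=O)OC)OC(C)=O)=CO[C@H](O)[C@@H]12 | intermediate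
25 | CNP0184381.3, the (1R,4aS,7S,8R,11aR,12S) 1-O-acetate of 24 | C=C1CC[C@H]2O[C@@]2(C)CC[C@@H]2C([C@H](C/C=C(\C)C(=O)OC)OC(C)=O)=CO[C@H](OC(C)=O)[C@@H]12 | target

## Step count and least certain steps

Total step count: 16. Longest linear sequence: 16 steps (1 to 25); compounds 6 and 19 and all reagents are commercial.

**Step 15 (key step).** The process most likely to go wrong is that intermolecular Michael addition and oligomerisation outrun the strained nine-membered transition state. This would be accompanied by drift of the C1 aldehyde into conjugation and by amine-triggered loss of the C12 acetate from the enal (addition–elimination).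
- *Fallback (known reaction type, no amine, no free C1 aldehyde):* it sets out from 22 and returns at 24. Only the C1 aldehyde of 22 has an acidic α-hydrogen, so soft enolisation (TBSCl, NaI, Et3N, MeCN) should give the C1 (E)-tert-butyldimethylsilyl dienol ether F1. This is cyclised as a thermal or Eu(fod)3-catalysed intramolecular inverse-demand oxa-Diels–Alder reaction of an enal with a silyl enol ether (dilute toluene), giving the 1-O-silyl acetal of the bicycle F2. Buffered fluoride (TBAF, AcOH) then releases lactol 24.
- *Limits:* stereocontrol would rest on the substrate alone, so diastereomers would have to be separated. If ring strain defeats every direct closure, the fragmentation route through A6 is the next resort.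

**Step 5 (C9–C10 coupling).** The allyl anion may attack the epoxide carbon C8 or open the epoxide by elimination instead of displacing the sulfonate at C9.
- *Fallback:* it sets out from 3 and returns at 8, making the C–C bond before the epoxide exists. Corey–Kim chlorination (NCS, Me2S) of 3 gives (2Z)-1-chloro-3-methylhept-2-en-6-yne F3. Allylic alkylation of dianion 7 with F3, a well-known reaction, gives (6Z)-7-methyl-3-methylideneundec-6-en-10-yn-1-ol F4. The electron-rich trisubstituted Z-alkene of F4 is then epoxidised under reagent control with a fructose-derived Shi ketone (Oxone, buffered). The enantiomeric series of the ketone is chosen to give the (2R,3S)-oxirane, and the 1,1-disubstituted alkene and the alkyne react more slowly.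
- *Price:* lower and less predictable enantioselectivity than the hydroxyl-directed epoxidation.

**Step 10 (allylboration).** Facial selectivity may be poor on the α-branched (Z)-enal, or the enal may isomerise to the E form before addition.
- *Fallback:* it sets out from 15 and returns at 17. Unselective allylation with allylboronic acid pinacol ester gives the C12-epimeric alcohols F5. Dess–Martin oxidation gives the cross-conjugated allyl ketone F6, and Corey–Bakshi–Shibata reduction with the (R)-methyl oxazaborolidine and catecholborane should deliver the (S)-alcohol 17, the alkenyl group acting as the large substituent.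

**Step 9 (formylation).** The 2-lithioallyl silyl ether may lose silanolate to give an allene, or the vinyllithium may attack the epoxide before it is formylated.
- *Fallback:* it sets out from 13 and returns at 15 by palladium-catalysed reductive carbonylation (Pd(PPh3)4, CO, slow addition of Bu3SnH, THF, 50 °C). This avoids any organolithium and makes no new compound (F0).

**Step 16 (anomeric acetylation).** Basic acylation may trap the wrong anomer, or open the lactol to the hydroxy-enol/dialdehyde manifold and epimerise C11a.
- *Fallback:* it sets out from 24 and returns at 25 by Mitsunobu esterification with acetic acid (PPh3, diisopropyl azodicarboxylate, AcOH, THF, 0 °C). This substitutes at C1 with inversion under neutral conditions and would convert a predominant cis-lactol into the trans-acetate; it makes no new compound (F0).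

## Further compounds

F1 | step 15 | C1 (E)-tert-butyldimethylsilyl dienol ether of 22 (TBSO–C1H=C11aH–C11(=C19H2); C3 enal unchanged) | C=C(/C=C/O[Si](C)(C)C(C)(C)C)CC[C@H]1O[C@@]1(C)CC/C=C(/C=O)[C@H](C/C=C(\C)C(=O)OC)OC(C)=O
F2 | step 15 | 1-O-tert-butyldimethylsilyl acetal of 24 | C=C1CC[C@H]2O[C@@]2(C)CC[C@@H]2C([C@H](C/C=C(\C)C(=O)OC)OC(C)=O)=CO[C@H](O[Si](C)(C)C(C)(C)C)[C@@H]12
F3 | step 5 | (2Z)-1-chloro-3-methylhept-2-en-6-yne | C#CCC/C(C)=C\CCl
F4 | step 5 | (6Z)-7-methyl-3-methylideneundec-6-en-10-yn-1-ol | C=C(CCO)CC/C=C(C)\CCC#C
F5 | step 10 | C12-epimeric mixture corresponding to 17 (4RS alcohol) | C=C(CCO[Si](C)(C)C(C)(C)C)CC[C@H]1O[C@@]1(C)CC/C=C(/CO[Si](C)(C)C(C)(C)C)C(O)CC=C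
F6 | step 10 | C12 ketone corresponding to 17 [(5Z)-octa-1,5-dien-4-one] | C=C(CCO[Si](C)(C)C(C)(C)C)CC[C@H]1O[C@@]1(C)CC/C=C(/CO[Si](C)(C)C(C)(C)C)C(=O)CC=C
F0 | step 9 | none | none
F0 | step 16 | none | none
A1 | alternative 1 | (2Z,6Z)-6-methylcyclonona-2,6-dien-1-one | O=C1CC/C=C(C)\CC/C=C\1
A2 | alternative 1 | trans-disubstituted (Z)-cyclononenone with the C1 dimethyl acetal at C11a and the methyl 3,3-dimethoxypropanoate-2-yl arm at C4a | O=C1CC/C=C(C)\CC[C@H]([C@H](C(=O)OC)C(OC)OC)[C@H]1C(OC)OC
A3 | alternative 2 | S-methyl xanthate of the C19 carbinol on the cyclopropane-fused (C9–C10–C11) eight-membered Z-cycloalkene bearing the 1-methoxy-dihydropyran-4-carboxylate | CSC(=S)OCC12CC1/C=C(C)\CC[C@@H]1C(C(=O)OC)=CO[C@H](OC)[C@@H]21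
A4 | alternative 2 | Z-cyclononene with C11 methylene fused to the 1-methoxy-dihydropyran-4-carboxylate | C=C1CC/C=C(C)\CC[C@@H]2C(C(=O)OC)=CO[C@H](OC)[C@@H]12
A5 | alternative 3 | tricyclic hydroxy tosylate (C7–C11 bonded hydrindane, C11 tertiary alcohol, C8 tosylate) fused to the 1-methoxy-dihydropyran-4-carboxylate | Cc1ccc(cc1)S(=O)(=O)OC1CCC2(O)C1(C)CC[C@@H]1C(C(=O)OC)=CO[C@H](OC)[C@@H]21
A6 | alternative 3 | Z-cyclononenone (C11 ketone) fused to the 1-methoxy-dihydropyran-4-carboxylate | O=C1CC/C=C(C)\CC[C@@H]2C(C(=O)OC)=CO[C@H](OC)[C@@H]12
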